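The grey run, the earlier neighbour of these flasks, turned its starting material slowly, and its readings give a price for each day spent in the flask.

in all of them: gas phase 30 mM (held)
- grey: starting material 0.34 M (fed, over 0.50 d); run made earlier
- west: starting material 0.17 M (fed, over 0.50 d); time 2.5 d
- north-east: starting material 0.17 M (fed, over 0.80 d); time 2.5 d
- south-west: starting material 0.17 M (fed, over 1.2 d); time 2.5 d
- north-west: starting material 0.17 M (fed, over 1.5 d); time 2.5 d
- north: starting material 0.17 M (fed, over 2.5 d); time 2.5 d

grey run (percent of the starting material charged)

| time / h | product / % | starting material / % |
|---|---|---|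
| 2.50 | 0 | 20.8 |
| 6.00 | 0 | 49.7 |
| 12.0 | 1.9 | 98.2 |
| 20.0 | 4.3 | 95.9 |

(scatter of a reading: 0.3 percentage points)

- at the start none of the gas phase is in solution
- "hardly changes" means that all values lie within two and a half points (for a concentration: within two and a half percent of the largest)
- percentages count the whole charge, also what has not yet gone in

- amount of product at the end, in percent of the starting material charged for west, north-east, south-west, north-west, north, in this order
- the shape of the row from first to last (falls all the way / rises, then falls / hardly changes / falls, then rises / rises all the way)

After the grey feed ended, starting material fell from 98.2% to 95.9% in 8.00 h. That is the share of the charge turned per day of waiting, the turning rate, 0.0690 d⁻¹, a pseudo-first-order constant.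

The second way uses a different reading, the product. A steady feed means that at its end in grey the portions have waited, on average, half the dosing time, 6.00 h. So 1.9% of product gives 0.0760 d⁻¹.

The two ways part by 0.17 percentage points at that reading, against a scatter of 0.3 points, but the drop of 2.3 points is a difference of two scattered readings, so take the turning rate as a rough reading of grey. A steady speed from the first hour means 3.45% at 12.0 h, but grey read less than that, 1.9%, so the grey speed was lower during the feed than after it.

Both ways come from a charge of 0.34 M, and west has half of that. If the smaller charge leaves more gas dissolved, the row below runs low. I commit to it anyway: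

product at the end = turning rate × (time − half the dosing time)

west: 0.0690 d⁻¹ × 2.25 d = 15.5%

north-east: 14.5%

south-west: 13.1%

north-west: 12.1%

north: 0.0690 d⁻¹ × 1.25 d = 8.62%

The forecast, lower than my row at west, gives 13%, 12%, 10.5%, 9.5% and 6.5%, a row that falls all the way, and says: “Slower feeding keeps less starting material present for less time”.

The flasks give 22.0%, 21.1%, 19.8%, 18.6% and 14.3%, a row that falls all the way.

    gas phase ⇌ dissolved gas, rate k1*(csat - [dissolved gas]) (kL = 2.64 × 10⁻⁵ s⁻¹)
    starting material + dissolved gas → product (k = 6.42 × 10⁻⁵ M⁻¹ s⁻¹)
    dissolved gas → decomposed reagent (k = 1.34 × 10⁻⁶ s⁻¹)

In west, product over waiting time is 0.0978 d⁻¹, more than the 0.0690 d⁻¹ read in grey, and the rate constant of the product step times the dissolved gas at 1.25 d, 0.0206 M, gives 0.114 d⁻¹. Gas phase went on dissolving in west while starting material became product: c(dissolved gas) stood at 0.0175 M after 0.500 d and 0.0216 M after 2.50 d, with decomposed reagent at 0.00542 M by then. In north, dosed to the end, product over waiting time is 0.114 d⁻¹, with c(dissolved gas) at 0.0220 M and 85.7% of the starting material left after 2.50 d.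

The data were generated by integration on assumed constants, noise included.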